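**Strategy.** The dioxolane is disconnected at the O–C4 bond (acid-chain numbering; C4 carries the acrylic acid). The key step exploits the cis relationship of the C4–O and C6–O bonds on the 1,2-dioxolane ring: the arms C3 and C7 are tied through one sacrificial carbon into a cyclohexene, made by Birch reduction of 1,3-diethylbenzene and desymmetrising epoxidation. The precursor, a trans-6-hydroperoxycyclohex-3-enol, then adds its C6 hydroperoxide across the ring to the iodonium ion of the C3=C4 alkene: one operation closes the dioxolane as a 6,7-dioxabicyclo[3.2.1]octane, fixes C4 by ring geometry and installs the iodide through which the carbocycle is cut open again.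

Key step: step 4

Remark (numbering): carbons are numbered as in the target acid (C1 = CO2H, C4 and C6 = dioxolane carbons, C5 = ring CH2, C10 = side-chain stereocentre); the extra ring carbon of compounds 2–6 is called the tether carbon.

Assumption: the D-fructose-derived Shi ketone delivers oxygen to 2 with the facial sense established for 1-substituted cyclohexenes; were the sense opposite, the enantiomeric ketone would be used.

**Route**

Step 1
Reactants: 1 1,3-diethylbenzene
Product: 2 1,5-diethylcyclohexa-1,4-diene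
Conditions: Li, NH3(l), THF, EtOH, −78 → −33 °C
Reagents that add atoms: none
Why: Birch reduction of a 1,3-dialkylbenzene protonates the two unsubstituted para-related positions, so both ethyl groups stay on the double bonds of the skipped diene and no stereocentre is formed.

Step 2
Reactants: 2 1,5-diethylcyclohexa-1,4-diene
Product: 3 (1S,6R)-1,3-diethyl-7-oxabicyclo[4.1.0]hept-3-ene
Conditions: Shi ketone (from D-fructose, 0.3 equiv), Oxone (0.9 equiv), K2CO3, Bu4NHSO4, MeCN/DMM/aq. borate buffer, 0 °C (unreacted 2 recycled)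
Reagents that add atoms: potassium peroxymonosulfate (Oxone), [K+].[O-]S(=O)(=O)OO
Why: Shi asymmetric epoxidation (chiral dioxirane, spiro transition state) desymmetrises the two homotopic trisubstituted alkenes and sets the future C6 and C7 in one event.

Step 3
Reactants: 3 (1S,6R)-1,3-diethyl-7-oxabicyclo[4.1.0]hept-3-ene
Product: 4 (1R,6R)-4,6-diethyl-6-hydroperoxycyclohex-3-en-1-ol (hydroperoxide trans to hydroxyl)
Conditions: anhydrous H2O2 in Et2O, phosphomolybdic acid (cat.), rt
Reagents that add atoms: hydrogen peroxide, OO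
Why: Acid-catalysed perhydrolysis of a trisubstituted epoxide opens the tertiary C–O bond with inversion (trans-diaxial), which places the C6 hydroperoxide anti to the C7 hydroxyl and leaves the remote alkene untouched.

Step 4
Reactants: 4 (1R,6R)-4,6-diethyl-6-hydroperoxycyclohex-3-en-1-ol
Product: 5 (1R,2R,4S,5S)-1,5-diethyl-4-iodo-6,7-dioxabicyclo[3.2.1]octan-2-ol
Conditions: NIS, NaHCO3, CH2Cl2, 0 °C, dark
Reagents that add atoms: N-iodosuccinimide, O=C1CCC(=O)N1I
Why: NIS adds I+ to the C3=C4 alkene and, in the half-chair with the C6 hydroperoxide axial, the terminal peroxy oxygen attacks the tertiary C4 of the transient iodonium ion from the face opposite to iodine (trans-diaxial opening), the proton going to succinimide. The closest known reaction type is the halogen-mediated cyclisation of unsaturated hydroperoxides (cycloperoxyhalogenation of cycloalkenyl hydroperoxides with N-halosuccinimides). The ring closed is the 1,2-dioxolane (O–O–C6–C5–C4), by 5-exo attack on the activated alkene, which at the same time creates the 6,7-dioxabicyclo[3.2.1]octane. The new C4 stereocentre is controlled by the carbocycle: a hydroperoxide held on C6 of the six-membered ring can bridge to C4 only on its own face, so the C4–O and C6–O bonds are necessarily cis and C4 follows from C6, while the C3 iodide is set anti to oxygen and is removed later. The step needs attack at C4 and not C3, and by the hydroperoxide and not the C7 hydroxyl: Markovnikov opening at the tertiary carbon gives the [3.2.1] and not the [2.2.2] peroxide, and the 1,3-diaxial α-effect hydroperoxide reaches C4 through a chair, whereas the hydroxyl would need a boat to form a strained 7-oxabicyclo[2.2.1]heptane.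

Step 5
Reactants: 5 (1R,2R,4S,5S)-1,5-diethyl-4-iodo-6,7-dioxabicyclo[3.2.1]octan-2-ol
Product: 6 (1R,2R,5S)-1,5-diethyl-6,7-dioxabicyclo[3.2.1]oct-3-en-2-ol
Conditions: DBU, toluene, 50 °C
Reagents that add atoms: none
Why: E2 dehydroiodination, in which the axial iodide has an anti-periplanar hydrogen only on the tether carbon (C4 is quaternary) and the peroxide carbons carry no hydrogen, so no Kornblum–DeLaMare cleavage is possible.

Step 6
Reactants: 6 (1R,2R,5S)-1,5-diethyl-6,7-dioxabicyclo[3.2.1]oct-3-en-2-ol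
Product: 8 (1R)-1-[(3R,5S)-3,5-diethyl-5-(hydroxymethyl)-1,2-dioxolan-3-yl]ethane-1,2-diol, via hydroxy dialdehyde 7 (not isolated)
Conditions: O3, CH2Cl2/MeOH, −78 °C; Me2S; then NaBH4, −78 → 0 °C
Reagents that add atoms: ozone, [O-][O+]=O
Why: Ozonolysis with reductive work-up cuts the carbocycle at its only C=C bond (C3/tether carbon), the dialkyl peroxide tolerating ozone, Me2S and NaBH4, and the two dioxolane stereocentres are not touched.

Step 7
Reactants: 8 (1R)-1-[(3R,5S)-3,5-diethyl-5-(hydroxymethyl)-1,2-dioxolan-3-yl]ethane-1,2-diol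
Product: 9 [(3S,5R)-5-[(4R)-2,2-dimethyl-1,3-dioxolan-4-yl]-3,5-diethyl-1,2-dioxolan-3-yl]methanol
Conditions: Me2C(OMe)2, PPTS (cat.), acetone, rt
Reagents that add atoms: 2,2-dimethoxypropane, COC(C)(C)OC
Why: Thermodynamic acetonide formation selects the terminal 1,2-diol (five-membered ring) and leaves the neopentyl primary alcohol at C3 free.

Step 8
Reactants: 9 [(3S,5R)-5-[(4R)-2,2-dimethyl-1,3-dioxolan-4-yl]-3,5-diethyl-1,2-dioxolan-3-yl]methanol
Product: 10 (3S,5R)-5-[(4R)-2,2-dimethyl-1,3-dioxolan-4-yl]-3,5-diethyl-1,2-dioxolane-3-carbaldehyde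
Conditions: Dess–Martin periodinane, NaHCO3, CH2Cl2, 0 °C → rt
Reagents that add atoms: none
Why: Dess–Martin oxidation converts the primary alcohol into a non-enolisable aldehyde under buffered conditions that leave peroxide and acetonide intact.

Step 9
Reactants: 10 (3S,5R)-5-[(4R)-2,2-dimethyl-1,3-dioxolan-4-yl]-3,5-diethyl-1,2-dioxolane-3-carbaldehyde
Product: 11 methyl (2E)-3-[(3S,5R)-5-[(4R)-2,2-dimethyl-1,3-dioxolan-4-yl]-3,5-diethyl-1,2-dioxolan-3-yl]prop-2-enoate
Conditions: (MeO)2P(O)CH2CO2Me, NaH, THF, 0 °C → rt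
Reagents that add atoms: trimethyl phosphonoacetate, COC(=O)CP(=O)(OC)OC
Why: Horner–Wadsworth–Emmons olefination with a stabilised phosphonate anion should give the (E)-C2=C3 enoate, and the α-quaternary aldehyde cannot epimerise.

Step 10
Reactants: 11 methyl (2E)-3-[(3S,5R)-5-[(4R)-2,2-dimethyl-1,3-dioxolan-4-yl]-3,5-diethyl-1,2-dioxolan-3-yl]prop-2-enoate
Product: 13 methyl (2E)-3-[(3S,5R)-3,5-diethyl-5-formyl-1,2-dioxolan-3-yl]prop-2-enoate, via diol 12 (not isolated)
Conditions: H5IO6, EtOAc, rt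
Reagents that add atoms: none
Why: Periodic acid hydrolyses the terminal acetonide and cleaves the liberated glycol in the same flask (Malaprade cleavage), excising the tether carbon as formaldehyde and unveiling the C7 aldehyde.

Step 11
Reactants: 14 (E)-pent-2-enal
Product: 15 (3R,4E)-hept-4-en-3-ol
Conditions: Et2Zn, (2R)-(+)-DAIB (cat.), toluene, 0 °C
Reagents that add atoms: diethylzinc, CC[Zn]CC
Why: Amino-alcohol-catalysed enantioselective 1,2-addition of diethylzinc to an enal (Noyori), in which the (2R)-catalyst should give the (R)-carbinol.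

Step 12
Reactants: 15 (3R,4E)-hept-4-en-3-ol
Product: 17 ethyl (3R,4E)-3-ethylhept-4-enoate, via ketene acetal 16 (not isolated)
Conditions: MeC(OEt)3, EtCO2H (cat.), 140 °C (−EtOH)
Reagents that add atoms: triethyl orthoacetate, CCOC(C)(OCC)OCC
Why: Johnson–Claisen rearrangement through a chair with the carbinol ethyl group equatorial transfers the C–O chirality suprafacially to the new C–C bond, which sets C10 as (R) together with the (E)-C11=C12 alkene.

Step 13
Reactants: 17 ethyl (3R,4E)-3-ethylhept-4-enoate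
Product: 18 (3R,4E)-3-ethylhept-4-en-1-ol
Conditions: LiAlH4, Et2O, 0 °C
Reagents that add atoms: none
Why: Hydride reduction of the ester to the primary alcohol leaves the isolated alkene and the stereocentre untouched.

Step 14
Reactants: 18 (3R,4E)-3-ethylhept-4-en-1-ol
Product: 19 5-{[(3R,4E)-3-ethylhept-4-en-1-yl]sulfanyl}-1-phenyl-1H-tetrazole
Conditions: 1-phenyl-1H-tetrazole-5-thiol, PPh3, DIAD, THF, 0 °C → rt
Reagents that add atoms: 1-phenyl-1H-tetrazole-5-thiol, Sc1nnnn1-c1ccccc1
Why: Mitsunobu thioetherification of a primary alcohol with the acidic tetrazole thiol.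

Step 15
Reactants: 19 5-{[(3R,4E)-3-ethylhept-4-en-1-yl]sulfanyl}-1-phenyl-1H-tetrazole
Product: 20 5-{[(3R,4E)-3-ethylhept-4-en-1-yl]sulfonyl}-1-phenyl-1H-tetrazole
Conditions: 30% H2O2, (NH4)6Mo7O24·4H2O (cat.), EtOH, 0 °C → rt
Reagents that add atoms: hydrogen peroxide, OO
Why: Molybdate-catalysed oxidation of sulfide to sulfone, under which an isolated disubstituted alkene is not epoxidised.

Step 16
Reactants: 20 5-{[(3R,4E)-3-ethylhept-4-en-1-yl]sulfonyl}-1-phenyl-1H-tetrazole
Product: 21 5-{[(4R,5E)-4-ethyloct-5-en-2-yl]sulfonyl}-1-phenyl-1H-tetrazole (mixture of epimers at the sulfonyl carbon)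
Conditions: KHMDS, THF, −78 °C; MeI
Reagents that add atoms: iodomethane, CI
Why: α-Methylation of the metallated tetrazolyl sulfone below the temperature of its self-condensation installs the C8 methyl branch, the new centre being irrelevant because it becomes sp2.

Step 17
Reactants: 13 methyl (2E)-3-[(3S,5R)-3,5-diethyl-5-formyl-1,2-dioxolan-3-yl]prop-2-enoate; 21 5-{[(4R,5E)-4-ethyloct-5-en-2-yl]sulfonyl}-1-phenyl-1H-tetrazole
Product: 22 methyl (2E)-3-[(3S,5R)-3,5-diethyl-5-[(1E,4R,5E)-4-ethyl-2-methylocta-1,5-dien-1-yl]-1,2-dioxolan-3-yl]prop-2-enoate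
Conditions: 21, KHMDS, DME, −60 °C; then 13, −60 °C → rt
Reagents that add atoms: none
Why: Julia–Kocienski olefination (addition, Smiles rearrangement, loss of SO2 and tetrazolate) forms C7=C8, and the (E)-isomer, with the bulky dioxolanyl group cis to methyl rather than to the branched chain, is expected to predominate.

Step 18
Reactants: 22 methyl (2E)-3-[(3S,5R)-3,5-diethyl-5-[(1E,4R,5E)-4-ethyl-2-methylocta-1,5-dien-1-yl]-1,2-dioxolan-3-yl]prop-2-enoate
Product: 23 (2E)-3-[(3S,5R)-3,5-diethyl-5-[(1E,4R,5E)-4-ethyl-2-methylocta-1,5-dien-1-yl]-1,2-dioxolan-3-yl]prop-2-enoic acid (target)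
Conditions: LiOH, THF/H2O, 0 °C → rt; then dilute HCl
Reagents that add atoms: lithium hydroxide, [Li+].[OH-]
Why: Saponification of the methyl ester, which the peroxide should survive because both peroxide carbons are fully substituted, and which touches no stereocentre.

**Compound list**

1 | 1,3-diethylbenzene | CCc1cccc(CC)c1 | starting material
2 | 1,5-diethylcyclohexa-1,4-diene | CCC1=CCC=C(CC)C1 | intermediate
3 | (1S,6R)-1,3-diethyl-7-oxabicyclo[4.1.0]hept-3-ene | CCC1=CC[C@H]2O[C@@]2(CC)C1 | intermediate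
4 | (1R,6R)-4,6-diethyl-6-hydroperoxycyclohex-3-en-1-ol | O[C@@H]1CC=C(CC)C[C@@]1(CC)OO | intermediate
5 | (1R,2R,4S,5S)-1,5-diethyl-4-iodo-6,7-dioxabicyclo[3.2.1]octan-2-ol | O[C@@H]1C[C@H](I)[C@]2(CC)C[C@@]1(CC)OO2 | intermediate
6 | (1R,2R,5S)-1,5-diethyl-6,7-dioxabicyclo[3.2.1]oct-3-en-2-ol | O[C@@H]1C=C[C@]2(CC)C[C@@]1(CC)OO2 | intermediate
7 | (2S)-2-[(3R,5S)-3,5-diethyl-5-formyl-1,2-dioxolan-3-yl]-2-hydroxyacetaldehyde | O=C[C@@H](O)[C@@]1(CC)C[C@](C=O)(CC)OO1 | intermediate (not isolated)
8 | (1R)-1-[(3R,5S)-3,5-diethyl-5-(hydroxymethyl)-1,2-dioxolan-3-yl]ethane-1,2-diol | OC[C@@H](O)[C@@]1(CC)C[C@](CO)(CC)OO1 | intermediate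
9 | [(3S,5R)-5-[(4R)-2,2-dimethyl-1,3-dioxolan-4-yl]-3,5-diethyl-1,2-dioxolan-3-yl]methanol | CC1(C)OC[C@@H](O1)[C@@]2(CC)C[C@](CO)(CC)OO2 | intermediate
10 | (3S,5R)-5-[(4R)-2,2-dimethyl-1,3-dioxolan-4-yl]-3,5-diethyl-1,2-dioxolane-3-carbaldehyde | CC1(C)OC[C@@H](O1)[C@@]2(CC)C[C@](C=O)(CC)OO2 | intermediate
11 | methyl (2E)-3-[(3S,5R)-5-[(4R)-2,2-dimethyl-1,3-dioxolan-4-yl]-3,5-diethyl-1,2-dioxolan-3-yl]prop-2-enoate | CC1(C)OC[C@@H](O1)[C@@]2(CC)C[C@](/C=C/C(=O)OC)(CC)OO2 | intermediate
12 | methyl (2E)-3-[(3S,5R)-5-[(1R)-1,2-dihydroxyethyl]-3,5-diethyl-1,2-dioxolan-3-yl]prop-2-enoate | OC[C@@H](O)[C@@]1(CC)C[C@](/C=C/C(=O)OC)(CC)OO1 | intermediate (not isolated)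
13 | methyl (2E)-3-[(3S,5R)-3,5-diethyl-5-formyl-1,2-dioxolan-3-yl]prop-2-enoate | O=C[C@@]1(CC)C[C@](/C=C/C(=O)OC)(CC)OO1 | intermediate
14 | (E)-pent-2-enal | CC/C=C/C=O | starting material
15 | (3R,4E)-hept-4-en-3-ol | CC[C@@H](O)/C=C/CC | intermediate
16 | (3R,4E)-3-[(1-ethoxyethenyl)oxy]hept-4-ene | C=C(OCC)O[C@H](CC)/C=C/CC | intermediate (not isolated)
17 | ethyl (3R,4E)-3-ethylhept-4-enoate | CC/C=C/[C@H](CC)CC(=O)OCC | intermediate
18 | (3R,4E)-3-ethylhept-4-en-1-ol | CC/C=C/[C@H](CC)CCO | intermediate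
19 | 5-{[(3R,4E)-3-ethylhept-4-en-1-yl]sulfanyl}-1-phenyl-1H-tetrazole | CC/C=C/[C@H](CC)CCSc1nnnn1-c1ccccc1 | intermediate
20 | 5-{[(3R,4E)-3-ethylhept-4-en-1-yl]sulfonyl}-1-phenyl-1H-tetrazole | CC/C=C/[C@H](CC)CCS(=O)(=O)c1nnnn1-c1ccccc1 | intermediate
21 | 5-{[(4R,5E)-4-ethyloct-5-en-2-yl]sulfonyl}-1-phenyl-1H-tetrazole (epimers at C2) | CC/C=C/[C@H](CC)CC(C)S(=O)(=O)c1nnnn1-c1ccccc1 | intermediate
22 | methyl (2E)-3-[(3S,5R)-3,5-diethyl-5-[(1E,4R,5E)-4-ethyl-2-methylocta-1,5-dien-1-yl]-1,2-dioxolan-3-yl]prop-2-enoate | CC/C=C/[C@H](CC)C/C(C)=C/[C@@]1(CC)C[C@](/C=C/C(=O)OC)(CC)OO1 | intermediate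
23 | (2E)-3-[(3S,5R)-3,5-diethyl-5-[(1E,4R,5E)-4-ethyl-2-methylocta-1,5-dien-1-yl]-1,2-dioxolan-3-yl]prop-2-enoic acid | CC/C=C/[C@H](CC)C/C(C)=C/[C@@]1(CC)C[C@](/C=C/C(=O)O)(CC)OO1 | target

**Step count.** Total: 18 steps. Longest linear sequence: 12 steps (steps 1–10, 17, 18).

**Steps most likely to fail**

Step 2. The chiral dioxirane may discriminate poorly between the enantiotopic alkene faces of a 1-alkylcyclohexene-type substrate, and over-oxidation to the bis-epoxide may compete. The fallback replaces asymmetric catalysis by resolution; it sets out from 2 and returns at 6. Epoxidation of 2 with m-CPBA (1 equiv, CH2Cl2, 0 °C) should give the racemic epoxide F1. Steps 3–5, carried out unchanged, should give the racemic hydroperoxy alcohol F2, the racemic iodide F3 and the racemic allylic alcohol F4. Lipase-catalysed transesterification (Burkholderia cepacia lipase, vinyl acetate, MTBE) is expected by Kazlauskas' rule to acylate the (2R)-enantiomer to the acetate F5. F5 is separated from the unreacted enantiomer and methanolysed (K2CO3, MeOH) to 6.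

Step 4. The iodonium ion may be captured by the C7 hydroxyl (transannular iodo-etherification), or iodine(I) may decompose the hydroperoxide before the peroxide bridge closes. The fallback uses mercury(II) in place of the halonium ion; it sets out from 4 and returns at 6. Cycloperoxymercuration with Hg(OAc)2 (CH2Cl2, 0 °C; then aq. KBr) is reversible and favours the more acidic hydroperoxide as the nucleophile; it should give the bromomercurio peroxide F6. Bromodemercuration (Br2, pyridine, CH2Cl2, 0 °C, dark) should give the bromide F7 with retention. DBU elimination as in step 5 then leads to 6.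

Step 17. E/Z control in forming the trisubstituted C7=C8 alkene may be poor, and the sulfonyl carbanion may add to the acrylate instead. The fallback builds a stereodefined vinyl iodide and cross-couples it; it sets out from 18 and 13 and returns at 22. Appel iodination of 18 (I2, PPh3, imidazole) should give the iodide F8, and PPh3 (MeCN, reflux) converts it into the phosphonium iodide F9. Deprotonation (NaHMDS, THF, −78 °C), iodination of the ylide (I2) and a second deprotonation generate the α-iodo ylide. This ylide should olefinate 13 Z-selectively (Stork–Zhao type) to the (Z)-vinyl iodide F10, with iodine cis to the dioxolane. Negishi methylation with retention (MeZnCl, Pd(t-Bu3P)2 cat., THF, rt) then gives 22.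

**Further compounds**

F1 | step 2 | racemic 1,3-diethyl-7-oxabicyclo[4.1.0]hept-3-ene | CCC1=CC[C@H]2O[C@@]2(CC)C1.CCC1=CC[C@@H]2O[C@]2(CC)C1
F2 | step 2 | racemic trans-4,6-diethyl-6-hydroperoxycyclohex-3-en-1-ol | O[C@@H]1CC=C(CC)C[C@@]1(CC)OO.O[C@H]1CC=C(CC)C[C@]1(CC)OO
F3 | step 2 | racemic 1,5-diethyl-4-iodo-6,7-dioxabicyclo[3.2.1]octan-2-ol | O[C@@H]1C[C@H](I)[C@]2(CC)C[C@@]1(CC)OO2.O[C@H]1C[C@@H](I)[C@@]2(CC)C[C@]1(CC)OO2
F4 | step 2 | racemic 1,5-diethyl-6,7-dioxabicyclo[3.2.1]oct-3-en-2-ol | O[C@@H]1C=C[C@]2(CC)C[C@@]1(CC)OO2.O[C@H]1C=C[C@@]2(CC)C[C@]1(CC)OO2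
F5 | step 2 | (1R,2R,5S)-1,5-diethyl-6,7-dioxabicyclo[3.2.1]oct-3-en-2-yl acetate | CC(=O)O[C@@H]1C=C[C@]2(CC)C[C@@]1(CC)OO2
F6 | step 4 | (1R,2R,4S,5S)-4-(bromomercurio)-1,5-diethyl-6,7-dioxabicyclo[3.2.1]octan-2-ol | O[C@@H]1C[C@H]([Hg]Br)[C@]2(CC)C[C@@]1(CC)OO2
F7 | step 4 | (1R,2R,4S,5S)-4-bromo-1,5-diethyl-6,7-dioxabicyclo[3.2.1]octan-2-ol | O[C@@H]1C[C@H](Br)[C@]2(CC)C[C@@]1(CC)OO2
F8 | step 17 | (3E,5R)-5-ethyl-7-iodohept-3-ene | CC/C=C/[C@H](CC)CCI
F9 | step 17 | [(3R,4E)-3-ethylhept-4-en-1-yl]triphenylphosphonium iodide | CC/C=C/[C@H](CC)CC[P+](c1ccccc1)(c1ccccc1)c1ccccc1.[I-]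
F10 | step 17 | methyl (2E)-3-[(3S,5R)-3,5-diethyl-5-[(1Z,4R,5E)-4-ethyl-2-iodoocta-1,5-dien-1-yl]-1,2-dioxolan-3-yl]prop-2-enoate | CC/C=C/[C@H](CC)C/C(I)=C/[C@@]1(CC)C[C@](/C=C/C(=O)OC)(CC)OO1
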